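**Plan**
- Retrosynthetic cuts, in order: the two gallate esters at O7 and O3'; the aryl ether bond O1–C8a of ring C; the C2–C1' bond (ketone from an amide and a ring B Grignard reagent); the C3–C4 bond (benzylic alkylation of a glycolate).
- Enabling feature: O1 is an aryl ether oxygen bound to C8a of ring A, and C8a carries no other substituent. Ring C can therefore be closed last by O-arylation of a C2 hydroxyl with a C8a bromide, with C2 and C3 already fixed in an open chain.
- Forward order: ring A benzylic bromide (bromine marks C8a and distinguishes O5 from O7), then C3–C4 by glycolate alkylation, C2–C1' by Weinreb ketone synthesis, reduction, closure of ring C, exchange of the allyl groups for galloyl groups, and global debenzylation.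
- Stereochemistry: C3 (S) comes from the (R)-4-benzyloxazolidinone-controlled alkylation; C2 (R) comes from a chelation-controlled ketone reduction anti to the C3 benzyloxy group. Neither centre is touched afterwards, which gives the 2,3-trans flavan.
- Protecting groups: allyl on O7 and O3' (the gallate sites); benzyl on O3, O5, O4' and on the gallate hydroxyls.

Key step: step 13

Remark: flavan numbering (O1, C2, C3, C4, C4a, C5 to C8, C8a, ring B primed) is used for all intermediates, and the catechol monoester at O3' is assumed not to migrate to O4' under neutral, base-free conditions.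

**Route**

Step 1
Reactants: 1 5-bromoresorcinol
Product: 3 2-bromo-4,6-dihydroxybenzaldehyde, via aryliminium chloride 2 (not isolated)
Conditions: POCl3, DMF, MeCN, 0 °C to rt; then H2O, 50 °C
Reagents that add atoms: N,N-dimethylformamide CN(C)C=O; water O
Why: Vilsmeier–Haack formylation, in which the chloroiminium ion attacks the resorcinol at C4 (para to one hydroxyl, ortho to the other, the orientation known for orcinol) and hydrolysis of iminium salt 2 releases the aldehyde, so that bromine sits ortho to the formyl carbon (future C8a next to C4a) and the two hydroxyls become distinct.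

Step 2
Reactants: 3 2-bromo-4,6-dihydroxybenzaldehyde
Product: 4 4-(allyloxy)-2-bromo-6-hydroxybenzaldehyde
Conditions: allyl bromide (1.05 equiv), CsHCO3, MeCN, 60 °C
Reagents that add atoms: allyl bromide C=CCBr
Why: Williamson etherification in which the hydroxyl para to the formyl group, being the more acidic and not hydrogen-bonded to the carbonyl, should be alkylated alone by a weak hydrogencarbonate base, as is established for 2,4-dihydroxybenzaldehyde; this puts allyl on the future O7.

Step 3
Reactants: 4 4-(allyloxy)-2-bromo-6-hydroxybenzaldehyde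
Product: 5 4-(allyloxy)-2-(benzyloxy)-6-bromobenzaldehyde
Conditions: BnBr, K2CO3, DMF, 50 °C
Reagents that add atoms: benzyl bromide BrCc1ccccc1
Why: Williamson etherification of the remaining hydrogen-bonded ortho hydroxyl, which needs the stronger carbonate base in DMF and places benzyl on the future O5.

Step 4
Reactants: 5 4-(allyloxy)-2-(benzyloxy)-6-bromobenzaldehyde
Product: 6 [4-(allyloxy)-2-(benzyloxy)-6-bromophenyl]methanol
Conditions: NaBH4, THF/MeOH, 0 °C
Reagents that add atoms: none
Why: Hydride reduction of the aromatic aldehyde to the benzylic alcohol, to which the aryl bromide and the allyl and benzyl ethers are inert.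

Step 5
Reactants: 6 [4-(allyloxy)-2-(benzyloxy)-6-bromophenyl]methanol
Product: 7 5-(allyloxy)-1-(benzyloxy)-3-bromo-2-(bromomethyl)benzene
Conditions: PBr3, Et2O, 0 °C
Reagents that add atoms: phosphorus tribromide BrP(Br)Br
Why: Conversion of the alcohol to the bromide through its phosphite ester with SN2 displacement by bromide, fast at 0 °C for this electron-rich benzylic alcohol; the bromide would be used at once without chromatography.

Step 6
Reactants: 8 (R)-4-benzyloxazolidin-2-one; 9 benzyloxyacetyl chloride
Product: 10 (R)-4-benzyl-3-[2-(benzyloxy)acetyl]oxazolidin-2-one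
Conditions: n-BuLi, THF, −78 °C; then 9, −78 to 0 °C
Reagents that add atoms: none
Why: N-Acylation of the lithiated oxazolidinone by the acid chloride, the standard entry to glycolate imides.

Step 7
Reactants: 10 (R)-4-benzyl-3-[2-(benzyloxy)acetyl]oxazolidin-2-one; 7 5-(allyloxy)-1-(benzyloxy)-3-bromo-2-(bromomethyl)benzene
Product: 11 (4R)-4-benzyl-3-{(2S)-3-[4-(allyloxy)-2-(benzyloxy)-6-bromophenyl]-2-(benzyloxy)propanoyl}oxazolidin-2-one
Conditions: NaN(SiMe3)2, THF, −78 °C; then 7, −78 to −40 °C
Reagents that add atoms: none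
Why: Auxiliary-controlled glycolate alkylation, in which the chelated (Z)-sodium enolate is shielded on one face by the C4 benzyl group of the (R)-oxazolidinone, so the benzylic bromide should add from the open face by SN2 and set the (2S) centre, the future C3, with its benzyl ether already in place.

Step 8
Reactants: 11 (4R)-4-benzyl-3-{(2S)-3-[4-(allyloxy)-2-(benzyloxy)-6-bromophenyl]-2-(benzyloxy)propanoyl}oxazolidin-2-one
Product: 12 (2S)-3-[4-(allyloxy)-2-(benzyloxy)-6-bromophenyl]-2-(benzyloxy)-N-methoxy-N-methylpropanamide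
Conditions: MeNHOMe·HCl, AlMe3, CH2Cl2, −10 to 0 °C
Reagents that add atoms: N,O-dimethylhydroxylamine hydrochloride CNOC.Cl
Why: Weinreb aminolysis of the imide, in which the aluminium amide formed from AlMe3 and the amine salt attacks the exocyclic carbonyl, assisted by coordination to the α-benzyloxy oxygen, and releases the auxiliary without touching the α-stereocentre.

Step 9
Reactants: 13 2-(allyloxy)phenol
Product: 14 2-(allyloxy)-4-bromophenol
Conditions: NBS, MeCN, 0 °C
Reagents that add atoms: N-bromosuccinimide O=C1CCC(=O)N1Br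
Why: Electrophilic aromatic bromination in which the free hydroxyl, the strongest director, sends bromine para to itself, and ring substitution of the phenol at 0 °C should be much faster than any reaction at the allyl double bond.

Step 10
Reactants: 14 2-(allyloxy)-4-bromophenol
Product: 15 2-(allyloxy)-1-(benzyloxy)-4-bromobenzene
Conditions: BnBr, K2CO3, DMF, rt
Reagents that add atoms: benzyl bromide BrCc1ccccc1
Why: Williamson etherification of the phenol, giving the aryl bromide with benzyl para and allyl meta to the halogen (future O4' and O3').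

Step 11
Reactants: 15 2-(allyloxy)-1-(benzyloxy)-4-bromobenzene; 12 (2S)-3-[4-(allyloxy)-2-(benzyloxy)-6-bromophenyl]-2-(benzyloxy)-N-methoxy-N-methylpropanamide
Product: 17 (2S)-1-[3-(allyloxy)-4-(benzyloxy)phenyl]-3-[4-(allyloxy)-2-(benzyloxy)-6-bromophenyl]-2-(benzyloxy)propan-1-one, via aryl Grignard reagent 16 (not isolated)
Conditions: 15, Mg, I2 (cat.), THF, 45 °C; then 12, THF, 0 °C; aq NH4Cl
Reagents that add atoms: none
Why: Grignard formation by magnesium insertion followed by Weinreb ketone synthesis, in which the N-methoxy-N-methylamide stops the addition at the ketone level, magnesium–bromine exchange with the ring A bromide is negligible at 0 °C, and the α-stereocentre is not enolised before the quench.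

Step 12
Reactants: 17 (2S)-1-[3-(allyloxy)-4-(benzyloxy)phenyl]-3-[4-(allyloxy)-2-(benzyloxy)-6-bromophenyl]-2-(benzyloxy)propan-1-one
Product: 18 (1R,2S)-1-[3-(allyloxy)-4-(benzyloxy)phenyl]-3-[4-(allyloxy)-2-(benzyloxy)-6-bromophenyl]-2-(benzyloxy)propan-1-ol
Conditions: Zn(BH4)2, Et2O, −20 °C
Reagents that add atoms: none
Why: Chelation-controlled reduction (Cram chelate model), in which zinc bridges the carbonyl oxygen and the α-benzyloxy oxygen and hydride is delivered to the face away from the C4 arylmethyl group, so the new (1R) carbinol (future C2) should stand anti to the C3 benzyloxy group.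

Step 13
Reactants: 18 (1R,2S)-1-[3-(allyloxy)-4-(benzyloxy)phenyl]-3-[4-(allyloxy)-2-(benzyloxy)-6-bromophenyl]-2-(benzyloxy)propan-1-ol
Product: 19 (2R,3S)-7-(allyloxy)-2-[3-(allyloxy)-4-(benzyloxy)phenyl]-3,5-bis(benzyloxy)chromane
Conditions: CuI (10 mol %), 3,4,7,8-tetramethyl-1,10-phenanthroline (20 mol %), Cs2CO3, toluene, 110 °C
Reagents that add atoms: none
Why: Cs2CO3 turns the C2 hydroxyl into its caesium alkoxide, which binds the phenanthroline-ligated monovalent copper; the copper alkoxide then activates the C8a–Br bond (oxidative addition to a trivalent copper aryl alkoxide) and C–O reductive elimination forms O1–C8a. The closest known reaction type is the copper-catalysed Ullmann-type O-arylation of aliphatic alcohols by aryl halides, which is established for secondary alcohols and for intramolecular chroman formation. Ring C closes as a six-membered ring at an sp2 carbon of ring A, formally 6-exo-trig with bromide as the exocyclic leaving group, through a seven-membered copper-containing ring. No stereocentre is created: neither the C2–O nor the C3–O bond is broken, so the anti arrangement from step 12 is carried over as the 2,3-trans chroman of (2R,3S) configuration. The step needs O-arylation to outrun β-hydride loss from the alkoxide (ketone formation with hydrodebromination), which the chelating tetramethylphenanthroline and the intramolecular six-ring geometry favour, and it needs a single mode of closure, which is secured because O3 is benzylated (no five-membered ring) and the only halogen sits at C8a.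

Step 14
Reactants: 19 (2R,3S)-7-(allyloxy)-2-[3-(allyloxy)-4-(benzyloxy)phenyl]-3,5-bis(benzyloxy)chromane
Product: 20 (2R,3S)-3,5-bis(benzyloxy)-2-[4-(benzyloxy)-3-hydroxyphenyl]chroman-7-ol
Conditions: Pd(PPh3)4 (5 mol %), morpholine, THF, rt
Reagents that add atoms: none
Why: Tsuji–Trost-type deallylation, in which zerovalent palladium ionises both aryl allyl ethers to allylpalladium phenoxides and morpholine captures the allyl groups, while the benzyl ethers and the chroman are inert and the aryl bromide that could have reacted with palladium is no longer present.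

Step 15
Reactants: 20 (2R,3S)-3,5-bis(benzyloxy)-2-[4-(benzyloxy)-3-hydroxyphenyl]chroman-7-ol; 21 3,4,5-tris(benzyloxy)benzoic acid
Product: 22 (2R,3S)-3,5-bis(benzyloxy)-2-{4-(benzyloxy)-3-[3,4,5-tris(benzyloxy)benzoyloxy]phenyl}chroman-7-yl 3,4,5-tris(benzyloxy)benzoate
Conditions: 21 (2.4 equiv), DCC, DMAP (cat.), CH2Cl2, 0 °C to rt
Reagents that add atoms: none
Why: Steglich esterification of the two phenols with the carbodiimide-activated acid under DMAP catalysis; O3, O5 and O4' are benzylated, so only O7 and O3' can be acylated.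

Step 16
Reactants: 22 (2R,3S)-3,5-bis(benzyloxy)-2-{4-(benzyloxy)-3-[3,4,5-tris(benzyloxy)benzoyloxy]phenyl}chroman-7-yl 3,4,5-tris(benzyloxy)benzoate
Product: 23 catechin 7,3'-di-O-gallate
Conditions: H2 (1 atm), Pd(OH)2 on carbon, THF/MeOH, rt
Reagents that add atoms: none
Why: Hydrogenolysis of all nine benzyl ethers over Pd(OH)2 on carbon under neutral conditions, which is established to leave aryl gallate esters and the O1–C2 bond of flavan-3-ols intact, and which is run without base so that the 3'-gallate has no occasion to migrate to O4'.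

**Compound list**
1 | 5-bromoresorcinol | Oc1cc(O)cc(Br)c1 | starting material
2 | N-[(2-bromo-4,6-dihydroxyphenyl)methylidene]-N-methylmethanaminium chloride (aryliminium chloride) | C[N+](C)=Cc1c(O)cc(O)cc1Br.[Cl-] | intermediate
3 | 2-bromo-4,6-dihydroxybenzaldehyde | O=Cc1c(O)cc(O)cc1Br | intermediate
4 | 4-(allyloxy)-2-bromo-6-hydroxybenzaldehyde | O=Cc1c(O)cc(OCC=C)cc1Br | intermediate
5 | 4-(allyloxy)-2-(benzyloxy)-6-bromobenzaldehyde | O=Cc1c(OCc2ccccc2)cc(OCC=C)cc1Br | intermediate
6 | [4-(allyloxy)-2-(benzyloxy)-6-bromophenyl]methanol | OCc1c(OCc2ccccc2)cc(OCC=C)cc1Br | intermediate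
7 | 5-(allyloxy)-1-(benzyloxy)-3-bromo-2-(bromomethyl)benzene | BrCc1c(OCc2ccccc2)cc(OCC=C)cc1Br | intermediate
8 | (R)-4-benzyloxazolidin-2-one | O=C1N[C@H](Cc2ccccc2)CO1 | starting material
9 | benzyloxyacetyl chloride | O=C(Cl)COCc1ccccc1 | starting material
10 | (R)-4-benzyl-3-[2-(benzyloxy)acetyl]oxazolidin-2-one | O=C(COCc1ccccc1)N1C(=O)OC[C@H]1Cc1ccccc1 | intermediate
11 | (4R)-4-benzyl-3-{(2S)-3-[4-(allyloxy)-2-(benzyloxy)-6-bromophenyl]-2-(benzyloxy)propanoyl}oxazolidin-2-one | O=C([C@H](Cc1c(OCc2ccccc2)cc(OCC=C)cc1Br)OCc1ccccc1)N1C(=O)OC[C@H]1Cc1ccccc1 | intermediate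
12 | (2S)-3-[4-(allyloxy)-2-(benzyloxy)-6-bromophenyl]-2-(benzyloxy)-N-methoxy-N-methylpropanamide | CON(C)C(=O)[C@H](Cc1c(OCc2ccccc2)cc(OCC=C)cc1Br)OCc1ccccc1 | intermediate
13 | 2-(allyloxy)phenol | C=CCOc1ccccc1O | starting material
14 | 2-(allyloxy)-4-bromophenol | C=CCOc1cc(Br)ccc1O | intermediate
15 | 2-(allyloxy)-1-(benzyloxy)-4-bromobenzene | C=CCOc1cc(Br)ccc1OCc1ccccc1 | intermediate
16 | [3-(allyloxy)-4-(benzyloxy)phenyl]magnesium bromide (aryl Grignard reagent) | C=CCOc1cc([Mg]Br)ccc1OCc1ccccc1 | intermediate
17 | (2S)-1-[3-(allyloxy)-4-(benzyloxy)phenyl]-3-[4-(allyloxy)-2-(benzyloxy)-6-bromophenyl]-2-(benzyloxy)propan-1-one | O=C(c1ccc(OCc2ccccc2)c(OCC=C)c1)[C@H](Cc1c(OCc2ccccc2)cc(OCC=C)cc1Br)OCc1ccccc1 | intermediate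
18 | (1R,2S)-1-[3-(allyloxy)-4-(benzyloxy)phenyl]-3-[4-(allyloxy)-2-(benzyloxy)-6-bromophenyl]-2-(benzyloxy)propan-1-ol | C=CCOc1cc(OCc2ccccc2)c(C[C@H](OCc2ccccc2)[C@H](O)c2ccc(OCc3ccccc3)c(OCC=C)c2)c(Br)c1 | intermediate
19 | (2R,3S)-7-(allyloxy)-2-[3-(allyloxy)-4-(benzyloxy)phenyl]-3,5-bis(benzyloxy)chromane | C=CCOc1cc(OCc2ccccc2)c2c(c1)O[C@H](c1ccc(OCc3ccccc3)c(OCC=C)c1)[C@@H](OCc1ccccc1)C2 | intermediate
20 | (2R,3S)-3,5-bis(benzyloxy)-2-[4-(benzyloxy)-3-hydroxyphenyl]chroman-7-ol | Oc1cc(OCc2ccccc2)c2c(c1)O[C@H](c1ccc(OCc3ccccc3)c(O)c1)[C@@H](OCc1ccccc1)C2 | intermediate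
21 | 3,4,5-tris(benzyloxy)benzoic acid | OC(=O)c1cc(OCc2ccccc2)c(OCc2ccccc2)c(OCc2ccccc2)c1 | starting material
22 | (2R,3S)-3,5-bis(benzyloxy)-2-{4-(benzyloxy)-3-[3,4,5-tris(benzyloxy)benzoyloxy]phenyl}chroman-7-yl 3,4,5-tris(benzyloxy)benzoate | O=C(Oc1cc(OCc2ccccc2)c2c(c1)O[C@H](c1ccc(OCc3ccccc3)c(OC(=O)c3cc(OCc4ccccc4)c(OCc4ccccc4)c(OCc4ccccc4)c3)c1)[C@@H](OCc1ccccc1)C2)c1cc(OCc2ccccc2)c(OCc2ccccc2)c(OCc2ccccc2)c1 | intermediate
23 | catechin 7,3'-di-O-gallate, (2R,3S)-3,5-dihydroxy-2-[4-hydroxy-3-(3,4,5-trihydroxybenzoyloxy)phenyl]chroman-7-yl 3,4,5-trihydroxybenzoate | O=C(Oc1cc(O)c2c(c1)O[C@H](c1ccc(O)c(OC(=O)c3cc(O)c(O)c(O)c3)c1)[C@@H](O)C2)c1cc(O)c(O)c(O)c1 | target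

**Step count**
Total: 16 steps. Longest linear sequence: 13 steps (steps 1 to 5, 7, 8, 11 to 16, from 5-bromoresorcinol).

**Steps most likely to fail**

Step 13. The copper-bound C2 alkoxide may lose its β-hydride faster than the metal inserts into the C8a–Br bond, which would return the ketone and reduce the carbon–bromine bond. The fallback changes the electrophile in a separate step and sets out from 18. Copper-catalysed aromatic Finkelstein exchange (CuI, NaI, trans-N,N'-dimethylcyclohexane-1,2-diamine, dioxane, 110 °C, no base, so the free alcohol does not couple) should give (1R,2S)-1-[3-(allyloxy)-4-(benzyloxy)phenyl]-3-[4-(allyloxy)-2-(benzyloxy)-6-iodophenyl]-2-(benzyloxy)propan-1-ol F1. Its far faster oxidative addition should allow the same closure with CuI, the tetramethylphenanthroline and Cs2CO3 at about 80 °C, where alkoxide oxidation is slower. The sequence comes back to the route at 19.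

Step 7. The sodium glycolate enolate decomposes above about −40 °C and may do so faster than it attacks a benzylic carbon flanked by bromine and a benzyloxy group. The fallback forms C3–C4 by aldol addition to the aldehyde instead and sets out from 5.
- The enantiomeric auxiliary is acylated with 9 as in step 6 to give (S)-4-benzyl-3-[2-(benzyloxy)acetyl]oxazolidin-2-one F2.
- Its dibutylboron enolate (Bu2BOTf, Et3N, CH2Cl2, −78 to 0 °C) adds to 5 in a syn-selective glycolate aldol reaction. Because the boron aldol and the sodium enolate alkylation use opposite enolate faces, the (S)-auxiliary is the one that should give (4S)-4-benzyl-3-{(2S,3R)-3-[4-(allyloxy)-2-(benzyloxy)-6-bromophenyl]-2-(benzyloxy)-3-hydroxypropanoyl}oxazolidin-2-one F3.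
- Ionic hydrogenation of the electron-rich benzylic alcohol (Et3SiH, CF3CO2H, CH2Cl2, 0 °C) removes the extra hydroxyl and should give (4S)-4-benzyl-3-{(2S)-3-[4-(allyloxy)-2-(benzyloxy)-6-bromophenyl]-2-(benzyloxy)propanoyl}oxazolidin-2-one F4.
- Aminolysis under the conditions of step 8 brings the sequence back to the route at 12.

Step 8. The aluminium amide may attack the ring carbonyl of the oxazolidinone instead of the hindered, α-branched exocyclic carbonyl, opening the auxiliary. The fallback separates cleavage from amide formation and sets out from 11. Hydroperoxide (LiOH, H2O2, THF/H2O, 0 °C), which is selective for the exocyclic acyl group, should give (2S)-3-[4-(allyloxy)-2-(benzyloxy)-6-bromophenyl]-2-(benzyloxy)propanoic acid F5. Carbodiimide coupling with N,O-dimethylhydroxylamine hydrochloride (EDC·HCl, HOBt, N-methylmorpholine, CH2Cl2) then returns to the route at 12.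

Further compounds
F1 | step 13 | (1R,2S)-1-[3-(allyloxy)-4-(benzyloxy)phenyl]-3-[4-(allyloxy)-2-(benzyloxy)-6-iodophenyl]-2-(benzyloxy)propan-1-ol | C=CCOc1cc(OCc2ccccc2)c(C[C@H](OCc2ccccc2)[C@H](O)c2ccc(OCc3ccccc3)c(OCC=C)c2)c(I)c1
F2 | step 7 | (S)-4-benzyl-3-[2-(benzyloxy)acetyl]oxazolidin-2-one | O=C(COCc1ccccc1)N1C(=O)OC[C@@H]1Cc1ccccc1
F3 | step 7 | (4S)-4-benzyl-3-{(2S,3R)-3-[4-(allyloxy)-2-(benzyloxy)-6-bromophenyl]-2-(benzyloxy)-3-hydroxypropanoyl}oxazolidin-2-one | O=C([C@@H](OCc1ccccc1)[C@H](O)c1c(OCc2ccccc2)cc(OCC=C)cc1Br)N1C(=O)OC[C@@H]1Cc1ccccc1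
F4 | step 7 | (4S)-4-benzyl-3-{(2S)-3-[4-(allyloxy)-2-(benzyloxy)-6-bromophenyl]-2-(benzyloxy)propanoyl}oxazolidin-2-one | O=C([C@@H](OCc1ccccc1)Cc1c(OCc2ccccc2)cc(OCC=C)cc1Br)N1C(=O)OC[C@@H]1Cc1ccccc1
F5 | step 8 | (2S)-3-[4-(allyloxy)-2-(benzyloxy)-6-bromophenyl]-2-(benzyloxy)propanoic acid | OC(=O)[C@H](Cc1c(OCc2ccccc2)cc(OCC=C)cc1Br)OCc1ccccc1
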